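**Retrosynthetic overview**

- 12 ⇒ nonadecyl radical + vinyl ketone 9. One pot makes the bond between chain C2 and chain C3 (counted from the ring) by radical conjugate addition and then closes the pyrrole at C2–C3 by aldol condensation.
- Enabling feature: in the pyrrole, N1–C2(CO2Me) is a glycine ester unit and C3, the ring carbon that carries the chain, is the masked ketone carbon of a (Z)-enaminone N1–C5=C4–C3(=O). Chain C2 is therefore the β-carbon of a vinyl ketone, a radical acceptor exactly where the chain has to be joined.
- 9 is released in the flask from the storable ammonium salt 6 ⇐ 5 ⇐ 3 ⇐ Danishefsky's diene 1 + Eschenmoser's salt 2 (which supplies chain C2), with glycine methyl ester 4. The radical comes from icosanoic acid 7 through its redox-active ester 8 with loss of CO2.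
- Ring order: no ring exists before the key step. The pyrrole, the only ring, is formed last, at carbon (C2–C3) and not at nitrogen.

Key step: step 5

Remark: the secondary enaminones 5, 6, 9 and 10 are drawn as their hydrogen-bonded Z isomers. As push–pull alkenes they equilibrate readily, so this geometry is taken as thermodynamically set.

**Step 1**
Reactants: 1 (E)-1-methoxy-3-(trimethylsilyloxy)buta-1,3-diene (Danishefsky's diene); 2 N,N-dimethylmethyleneiminium iodide (Eschenmoser's salt)
Product: 3 (1E)-5-(dimethylamino)-1-methoxypent-1-en-3-one
Conditions: CH2Cl2, −78 °C → 0 °C; then sat. aq. NaHCO3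
Reagents that add atoms: none
Why: Mukaiyama–Mannich reaction, in which the silyl dienol ether attacks the preformed iminium ion through its terminal CH2 and loss of the silyl group to iodide leaves the E-configured β-methoxy enone intact.

**Step 2**
Reactants: 3 (1E)-5-(dimethylamino)-1-methoxypent-1-en-3-one; 4 glycine methyl ester hydrochloride
Product: 5 methyl N-[(1Z)-5-(dimethylamino)-3-oxopent-1-en-1-yl]glycinate
Conditions: Et3N (1.05 equiv), MeOH, 0 °C → rt
Reagents that add atoms: none
Why: Addition–elimination of the primary amine at the β-carbon of the β-methoxy enone (vinylogous transamidation), the Z geometry being set thermodynamically by the intramolecular N–H···O=C hydrogen bond.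

**Step 3**
Reactants: 5 methyl N-[(1Z)-5-(dimethylamino)-3-oxopent-1-en-1-yl]glycinate
Product: 6 (4Z)-5-[(2-methoxy-2-oxoethyl)amino]-N,N,N-trimethyl-3-oxopent-4-en-1-aminium iodide
Conditions: MeI (1.5 equiv), acetone, 0 °C → rt, dark; salt precipitated with Et2O and filtered
Reagents that add atoms: iodomethane, CI
Why: Menshutkin quaternisation at the tertiary alkylamine, by far the most nucleophilic site because the enaminone nitrogen is a vinylogous amide, should give a crystalline latent vinyl ketone.

**Step 4**
Reactants: 7 icosanoic acid
Product: 8 1,3-dioxoisoindolin-2-yl icosanoate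
Conditions: N-hydroxyphthalimide, DIC, DMAP (cat.), CH2Cl2, rt
Reagents that add atoms: N-hydroxyphthalimide, O=C1c2ccccc2C(=O)N1O
Why: Steglich-type carbodiimide esterification should give the redox-active N-acyloxyphthalimide ester of the C20 acid.

**Step 5**
Reactants: 6 (4Z)-5-[(2-methoxy-2-oxoethyl)amino]-N,N,N-trimethyl-3-oxopent-4-en-1-aminium iodide (1.5 equiv); 8 1,3-dioxoisoindolin-2-yl icosanoate
Product: 12 methyl 3-henicosyl-1H-pyrrole-2-carboxylate, via vinyl ketone 9 (not isolated), via keto-enaminone 10 (not isolated), via aldol adduct 11 (not isolated)
Conditions: iPr2NEt, CH2Cl2, 0 °C; then 8, Ru(bpy)3(PF6)2 (1 mol %), Hantzsch ester (1.5 equiv), blue LEDs, rt; then concentrate, NaOMe (excess), MeOH–THF, 60 °C (one pot)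
Reagents that add atoms: none
Why: The amine base triggers E1cB loss of trimethylamine from 6 to unveil the cross-conjugated vinyl ketone 9; single-electron reduction of 8 by the photoreduced ruthenium catalyst (Hantzsch ester as terminal reductant) expels phthalimide and CO2, the nonadecyl radical adds to the unsubstituted CH2 terminus of 9 (Giese addition), and the α-keto radical is reduced and protonated to ketone 10. Methoxide then generates the glycinate carbanion, which attacks the C3 ketone in an intramolecular aldol reaction (5-exo-trig, enolexo) that closes the pyrrole at its C2–C3 bond, and aldol 11 loses water to aromatise. The closest known reaction types are the decarboxylative radical conjugate addition of N-acyloxyphthalimides to vinyl ketones and the base-mediated cyclisation of N-(3-oxoalk-1-enyl)glycinates to pyrrole-2-carboxylates (Knorr-type closure at carbon). No stereocentre has to be controlled, since the two carbinol centres of 11 are erased on dehydration. The step needs the nucleophilic radical to choose the vinyl terminus over the aminovinyl terminus, which is secured by push–pull donation from nitrogen into the C4=C5 bond and by the substituent on C5. Ring closure needs the Z enaminone, which the N–H···O=C hydrogen bond and the low rotation barrier of the push–pull alkene provide, and methoxide in methanol matches the methyl ester so that no ester exchange can occur.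

**Compound list**

1 | (E)-1-methoxy-3-(trimethylsilyloxy)buta-1,3-diene (Danishefsky's diene) | CO/C=C/C(=C)O[Si](C)(C)C | starting material
2 | N,N-dimethylmethyleneiminium iodide (Eschenmoser's salt) | C=[N+](C)C.[I-] | starting material
3 | (1E)-5-(dimethylamino)-1-methoxypent-1-en-3-one | CO/C=C/C(=O)CCN(C)C | intermediate
4 | glycine methyl ester hydrochloride | COC(=O)CN.Cl | starting material
5 | methyl N-[(1Z)-5-(dimethylamino)-3-oxopent-1-en-1-yl]glycinate | COC(=O)CN/C=C\C(=O)CCN(C)C | intermediate
6 | (4Z)-5-[(2-methoxy-2-oxoethyl)amino]-N,N,N-trimethyl-3-oxopent-4-en-1-aminium iodide | COC(=O)CN/C=C\C(=O)CC[N+](C)(C)C.[I-] | intermediate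
7 | icosanoic acid | CCCCCCCCCCCCCCCCCCCC(=O)O | starting material
8 | 1,3-dioxoisoindolin-2-yl icosanoate | CCCCCCCCCCCCCCCCCCCC(=O)ON1C(=O)c2ccccc2C1=O | intermediate
9 | methyl N-[(1Z)-3-oxopenta-1,4-dien-1-yl]glycinate | COC(=O)CN/C=C\C(=O)C=C | intermediate
10 | methyl N-[(1Z)-3-oxotetracos-1-en-1-yl]glycinate | CCCCCCCCCCCCCCCCCCCCCC(=O)/C=C\NCC(=O)OC | intermediate
11 | methyl 3-henicosyl-3-hydroxy-2,3-dihydro-1H-pyrrole-2-carboxylate (racemic mixture of diastereomers) | CCCCCCCCCCCCCCCCCCCCCC1(O)C=CNC1C(=O)OC | intermediate
12 | methyl 3-henicosyl-1H-pyrrole-2-carboxylate | CCCCCCCCCCCCCCCCCCCCCc1cc[nH]c1C(=O)OC | target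

**Step count**

Total steps: 5. Longest linear sequence: 4 (steps 1, 2, 3, 5).

**Steps most likely to fail**

Step 5. The vinyl ketone released in the flask may be consumed before the alkyl radical is captured, either by attack of the nucleophilic enaminone α-carbon of one molecule on the vinyl ketone of another or by radical oligomerisation. The primary radical may also be reduced prematurely by hydrogen transfer from the dihydropyridine, and ring closure in the crude mixture may stall or be accompanied by ester hydrolysis by the water released. The fallback sets out from 8 and comes back to the route at 12. It keeps the radical conjugate addition for the same chain bond but uses a simple acceptor and closes the ring by an independent classical method. Giese addition of the radical from 8 to acrolein under the same photoredox conditions should give docosanal F1. Henry reaction with nitromethane (catalytic base) should give racemic 1-nitrotricosan-2-ol F2, and dehydration (MsCl, Et3N) should give (1E)-1-nitrotricos-1-ene F3. Barton–Zard reaction of F3 with methyl isocyanoacetate (K2CO3, MeOH–THF) should then deliver 12 directly.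

Step 2. Dimethylamine may be lost from the β-amino ketone under the amine conditions, and the vinyl ketone so formed may be captured by glycine ester through aza-Michael addition; free glycine ester may also self-condense. The fallback sets out from 8 (together with 4) and comes back at 10, which is then isolated and cyclised with NaOMe in MeOH–THF as in the last stage of step 5. It replaces the vinyl ketone acceptor by a homoenolate donor, so the glycine unit is introduced on a saturated keto acetal. Kulinkovich reaction of methyl 3,3-dimethoxypropanoate (EtMgBr, cat. Ti(OiPr)4) should give 1-(2,2-dimethoxyethyl)cyclopropan-1-ol F4. Nickel-catalysed ring-opening coupling of its homoenolate with 8 should form the same chain bond and give 1,1-dimethoxytetracosan-3-one F5. Condensation of F5 with 4 (NaOAc, MeOH) should give 10.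

Step 3. Hofmann-type elimination may set in during quaternisation, with unreacted tertiary amine acting as the base, and the enaminone may be methylated competitively. The fallback sets out from 5 and comes back at 9. It replaces the ammonium leaving group by a thermal syn-elimination under neutral conditions. Oxidation of 5 with mCPBA (CH2Cl2, −78 → 0 °C) should give (4Z)-5-[(2-methoxy-2-oxoethyl)amino]-N,N-dimethyl-3-oxopent-4-en-1-amine N-oxide F6. Cope elimination of F6 on warming to room temperature should give a CH2Cl2 solution of 9, which after a bicarbonate wash enters step 5 at the radical addition stage without the amine base.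

**Further compounds**

F1 | step 5 | docosanal | CCCCCCCCCCCCCCCCCCCCCC=O
F2 | step 5 | 1-nitrotricosan-2-ol (racemic) | CCCCCCCCCCCCCCCCCCCCCC(O)C[N+](=O)[O-]
F3 | step 5 | (1E)-1-nitrotricos-1-ene | CCCCCCCCCCCCCCCCCCCCC/C=C/[N+](=O)[O-]
F4 | step 2 | 1-(2,2-dimethoxyethyl)cyclopropan-1-ol | COC(CC1(O)CC1)OC
F5 | step 2 | 1,1-dimethoxytetracosan-3-one | CCCCCCCCCCCCCCCCCCCCCC(=O)CC(OC)OC
F6 | step 3 | (4Z)-5-[(2-methoxy-2-oxoethyl)amino]-N,N-dimethyl-3-oxopent-4-en-1-amine N-oxide | COC(=O)CN/C=C\C(=O)CC[N+](C)(C)[O-]
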